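## Analysis of the target

Iridal (35) is a monocyclic C30 triterpenoid. One cyclohexane ring (C6–C11 in iridal numbering) carries all the functionality except the three trisubstituted alkenes of the homofarnesyl chain C12–C23, two of which are stereogenic and (E). The ring has three contiguous stereocentres: C6 (R) with the 3-hydroxypropyl arm C5–C3, the quaternary C11 (S) with a methyl group and the chain, and C10 (S) with a methyl group and a tertiary hydroxyl. The C10 hydroxyl, the C11 methyl and the C6 arm lie on one face of the ring; the chain and the C10 methyl lie on the other, so the hydroxyl is trans to the chain. C7 bears an exocyclic tetrasubstituted alkene to C2, with the aldehyde carbon C1 cis to C6, which is the (Z) geometry. The sensitive groups are the enal (base removes the γ-hydrogens at C6 and C8, which epimerises C6, moves the alkene or scrambles its geometry), the tertiary alcohol (ionisation under acid) and the 1,5-polyene (acid-induced cyclisation, electrophilic oxidants). The synthesis is hard because C10 and C11 are adjacent fully substituted carbons, because the tetrasubstituted alkene sits next to a branched ring carbon, and because the polyene must be carried without damage. The route rests on the C10–C11 bond: C10 with its methyl and hydroxyl is the carbon of a methyl ketone ketyl, and C11 with its methyl and the first two chain carbons C12–C13 is the β-carbon of a β-methyl enoate, so reductive closure of this bond makes the ring and both centres at once.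

## Retrosynthetic reasoning

35 ⇒ 34. Only the C3–O bond to the 4-methoxybenzyl group is cut. This ether is removed oxidatively at neutral pH, which the enal tolerates, and it is orthogonal to the silyl ethers used elsewhere.

34 ⇒ 31 ⇒ 30. The C7=C2 alkene is traced to the tertiary 2-propenyl carbinol 31, and the C7–C2 bond is then cut to give ketone 30 and a 2-propenyl organometallic. Direct olefination of this hindered, α-branched ketone with a stabilised phosphorus reagent would be slow and would leave the geometry to chance. A small, non-basic nucleophile adds instead, and an oxidative 1,3-transposition then creates alkene and aldehyde together in a cyclic sigmatropic transition state, which has to place C1 cis to C6.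

30 ⇒ 29 ⇒ 28. The C7 carbonyl is taken back to a silyl-protected secondary alcohol. This oxygen is the aldol handle of the early steps and the equatorial anchor of the ring closure, so it is carried as an ether until the chain is in place.

28 ⇒ 21 + 26. The C13–C14 bond is cut. This leaves on the ring exactly the two carbons C12–C13 that an enoate supplies, keeps the three chain alkenes away from the reductive and oxidative steps of ring construction, and brings in the (E)-C14=C15 alkene preformed. The forward step is an sp3–sp2 cross-coupling of the organozinc 27 (from iodide 21) with alkenyl iodide 26, with retention of alkene geometry.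

26 ⇒ 24 ⇒ 22. The C15–methyl and C14–iodine bonds come from syn-methylmetalation of alkyne 24, which fixes the (E) geometry by mechanism. The alkyne comes from methyl ketone 22, which already holds the other (E)-alkene.

21 ⇒ 20 ⇒ 19 ⇒ 18. The iodide is derived from the ester of 18 by reduction and substitution. The C10 hydroxyl is capped as a triethylsilyl ether first, because a free 1,4-hydroxy iodide would close to a five-membered cyclic ether and would quench the organozinc.

18 ⇒ 16. The C10–C11 bond is cut: reductive coupling of the C10 methyl ketone with the β-carbon of the (E)-β-methyl enoate. This is the only disconnection that forms the ring and both fully substituted centres in one step from an acyclic chain, and its ester is precisely C13. The forward reaction must close 6-exo, place the C12–C13 arm trans to the C6 arm and the hydroxyl trans to the C12–C13 arm, and outrun simple reduction.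

16 ⇒ 15. The C10 carbonyl is carried as a terminal alkene and revealed by aerobic palladium-catalysed oxidation. No ketal has to be made or hydrolysed, and no acid step is run on a substrate with a γ-epimerisable centre and a silyl ether.

15 ⇒ 12 + 13, and 12 ⇒ 11 ⇒ 10 ⇒ 9. The C11=C12 bond is made by olefination of methyl ketone 12 with phosphonate 13. The C11–methyl bond comes from a methyl organometallic and Weinreb amide 11, which is reached from aldol adduct 9 by aminolysis (10) and silylation.

9 ⇒ 6 + 7. The C6–C7 bond is cut in an auxiliary-controlled syn-aldol between imide 6 and aldehyde 7. It sets C6, which persists to the target, and C7, which is temporary. Their syn relation becomes a trans-diequatorial pair in the ring and so locks the chair through which the key step transfers chirality to C10 and C11. The (R)-auxiliary 4 gives the required absolute sense.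

6 ⇒ 3 + 4, and 3 ⇒ 1. N-Acylation of 4 with acid 3 gives the imide. Acid 3 results from opening lactone 1 and etherifying the liberated hydroxyl in the same flask, so the C3–C6 arm is bought with its oxygen already in place.

## Alternatives that were turned down

Alternative 1: The ring is taken as given, and the C11–C12 and C6–C5 bonds are cut on enone A2, (4S)-3,4-dimethyl-4-(triethylsilyloxy)cyclohex-2-en-1-one. In the forward step an organocopper reagent made from homofarnesyl iodide A3 adds to C11, and the enolate is trapped at C6 by an allyl halide to give ketone A1.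
- For: two carbon–carbon bonds, two stereocentres and the whole chain arrive in one flask, and the C7 carbonyl is already present, so no protection or oxidation at C7 is needed. On convergence and step count this plan is stronger than the chosen one.
- Against: the β-carbon C11 is disubstituted and flanked by the fully substituted C10, a situation in which conjugate additions are slow and need strong activation. The elaborate chain must be used as the organometallic, normally in excess. Face selection at C11 depends on telling a silyloxy group from a methyl group on one carbon. C-Allylation of the hindered enolate competes with proton transfer and O-allylation. A2 needs its own enantioselective synthesis of a tertiary alcohol, and the allyl group must later be hydroborated beside three trisubstituted alkenes.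
- Comparison: the chosen route instead forms the congested bond intramolecularly under the control of two aldol-derived centres (16 to 18) and spends the chain in a near-stoichiometric cross-coupling (21 + 26). The endgame at C7 is common to both.

Alternative 2: The C6–C11 bond is cut. The substrate is epoxide A5, a trans-10,11-epoxide tethered to a (Z)-trimethylsilyl enol ether; the epoxide is available by catalytic asymmetric epoxidation of an allylic alcohol. In the forward step a methylaluminium Lewis acid activates the epoxide, and the enol ether carbon C6 opens it at the tertiary carbon C11 with inversion to give 4-hydroxycyclohexanone A4.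
- For: C11 is set stereospecifically from a catalytically made epoxide, the chain is present from the start so no fragment coupling is needed, and C7 is already a ketone. On these points it is as strong as or stronger than the chosen route.
- Against: C10 in A4 is a secondary carbinol. Its methyl group would have to be added later to a C10 ketone next to the quaternary C11, in competition with the C7 ketone and with unproven facial selectivity. A Lewis-acid-activated tertiary epoxide next to three nucleophilic alkenes also invites hydride shift to a carbonyl compound and cation–olefin side reactions. The trisubstituted enol ether must be made regio- and stereoselectively, and the C6 configuration depends on a chair-versus-boat preference.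
- Comparison: the chosen route delivers C10 with both its methyl and its hydroxyl in the ring-closing step (18), at the price of a longer linear sequence.

Alternative 3: The C6–C7 bond is cut. The substrate is the acyclic (Z)-enol triflate A7 of a β-keto ester, which carries an (E)-homoallylic alcohol. In the forward step zerovalent palladium inserts into the C7–OTf bond, the alkenylpalladium adds across C6=C5 (6-exo-trig), and the metal migrates from C5 to C3 to release aldehyde A6.
- For: the geometry of the tetrasubstituted alkene is fixed by the enol triflate and transferred with retention, and C3 is oxygenated in the same step. This is the element the chosen route controls least securely (31 to 34), and on it alternative 3 is clearly stronger.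
- Against: C10 in A6 is again a secondary silyl ether, so the methyl group must be added late beside an enoate. The new stereocentre C6 has to be induced by the neighbouring quaternary C11, whose methyl and chain methylene differ little in size. A tetrasubstituted alkenylpalladium must insert into a 1,2-disubstituted alkene and then walk over two methylenes without stopping, in a molecule with three further alkenes. A7 already needs the C10 and C11 centres made acyclically.
- Comparison: the chosen route gives up the elegant alkene control but secures all three ring stereocentres through one chair transition state, and it defers the geometry question to a sigmatropic step with a fallback.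

Key step: step 9

Remark on the chemistry: positions are numbered as in iridal throughout (C1 aldehyde carbon, C3 carbinol carbon, ring C6–C11, chain C12–C23), and 22 is taken as the isomerically pure (E)-ketone.

## Route

Step 1
Reactants: 1 δ-valerolactone
Product: 3 5-[(4-methoxybenzyl)oxy]pentanoic acid, via potassium 5-hydroxypentanoate 2 (not isolated)
Conditions: KOH (powdered), 4-methoxybenzyl chloride, toluene, reflux; then aq. HCl, 0 °C
Reagents that add atoms: 4-methoxybenzyl chloride, COc1ccc(CCl)cc1; potassium hydroxide, [K+].[OH-]
Why: Hydroxide opens the lactone to 2, whose alkoxide is benzylated under Williamson conditions; any 4-methoxybenzyl ester formed is saponified in the same pot, so acidification should give the ether acid.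

Step 2
Reactants: 3 5-[(4-methoxybenzyl)oxy]pentanoic acid; 4 (R)-4-benzyl-1,3-oxazolidin-2-one
Product: 6 (R)-4-benzyl-3-{5-[(4-methoxybenzyl)oxy]pentanoyl}-1,3-oxazolidin-2-one, via mixed pivalic anhydride 5 (not isolated)
Conditions: t-BuCOCl, Et3N, THF, −20 °C; then 4, LiCl, −20 °C → rt
Reagents that add atoms: none
Why: Standard N-acylation of an Evans auxiliary through a mixed anhydride; the hindered pivaloyl carbonyl directs the LiCl-activated oxazolidinone to the desired acyl group.

Step 3
Reactants: 6 (R)-4-benzyl-3-{5-[(4-methoxybenzyl)oxy]pentanoyl}-1,3-oxazolidin-2-one; 7 pent-4-enal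
Product: 9 (R)-4-benzyl-3-{(2R,3S)-3-hydroxy-2-[3-(4-methoxybenzyloxy)propyl]hept-6-enoyl}-1,3-oxazolidin-2-one, via dibutylboron (Z)-enolate 8 (not isolated)
Conditions: n-Bu2BOTf, i-Pr2NEt, CH2Cl2, 0 °C; 7, −78 → 0 °C; then pH 7 buffer, MeOH, 30% H2O2, 0 °C
Reagents that add atoms: none
Why: Evans syn-aldol reaction: the (Z)-boron enolate reacts through a closed Zimmerman–Traxler chair on the enolate face opposite the benzyl group, which sets C6 and C7 syn with the (2R,3S) configuration of the acyl chain. The terminal alkene is inert to the buffered peroxide work-up.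

Step 4
Reactants: 9 (R)-4-benzyl-3-{(2R,3S)-3-hydroxy-2-[3-(4-methoxybenzyloxy)propyl]hept-6-enoyl}-1,3-oxazolidin-2-one
Product: 10 (2R,3S)-3-hydroxy-N-methoxy-2-[3-(4-methoxybenzyloxy)propyl]-N-methylhept-6-enamide
Conditions: MeNH(OMe)·HCl, Me3Al, CH2Cl2, −20 → 0 °C; aq. KNaC4H4O6
Reagents that add atoms: N,O-dimethylhydroxylamine hydrochloride, CNOC.Cl
Why: Aluminium amide aminolysis of the imide to the Weinreb amide; it is run before silylation because the aluminium alkoxide at C7 delivers the amide to the exocyclic carbonyl, whereas a silylated adduct tends to open at the ring carbonyl.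

Step 5
Reactants: 10 (2R,3S)-3-hydroxy-N-methoxy-2-[3-(4-methoxybenzyloxy)propyl]-N-methylhept-6-enamide
Product: 11 (2R,3S)-3-[(tert-butyldimethylsilyl)oxy]-N-methoxy-2-[3-(4-methoxybenzyloxy)propyl]-N-methylhept-6-enamide
Conditions: t-BuMe2SiOTf, 2,6-lutidine, CH2Cl2, −78 → 0 °C
Reagents that add atoms: tert-butyldimethylsilyl triflate, CC(C)(C)[Si](C)(C)OS(=O)(=O)C(F)(F)F
Why: Silyl triflate silylation of a secondary alcohol; the bulky ether blocks retro-aldol and β-elimination, later holds C7 equatorial, and lasts until the fluoride step.

Step 6
Reactants: 11 (2R,3S)-3-[(tert-butyldimethylsilyl)oxy]-N-methoxy-2-[3-(4-methoxybenzyloxy)propyl]-N-methylhept-6-enamide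
Product: 12 (3R,4S)-4-[(tert-butyldimethylsilyl)oxy]-3-[3-(4-methoxybenzyloxy)propyl]oct-7-en-2-one
Conditions: MeMgBr, THF, 0 °C; aq. NH4Cl
Reagents that add atoms: methylmagnesium bromide, C[Mg]Br
Why: Weinreb ketone synthesis; the stable magnesium chelate prevents over-addition and keeps the α-centre C6 from enolising before work-up.

Step 7
Reactants: 12 (3R,4S)-4-[(tert-butyldimethylsilyl)oxy]-3-[3-(4-methoxybenzyloxy)propyl]oct-7-en-2-one; 13 triethyl phosphonoacetate
Product: 15 ethyl (2E,4S,5S)-5-[(tert-butyldimethylsilyl)oxy]-4-[3-(4-methoxybenzyloxy)propyl]-3-methylnona-2,8-dienoate, via sodium phosphonoacetate carbanion 14 (not isolated)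
Conditions: NaH, 13, THF, 0 °C; then 12, reflux
Reagents that add atoms: none
Why: Horner–Wadsworth–Emmons olefination of a methyl ketone; the branched C6 substituent should end up trans to the ester for steric reasons, giving the (E)-β-methyl enoate, and any (Z)-isomer is removed here by chromatography. The weakly basic phosphonate anion enolises the ketone mainly on the methyl side, which spares C6.

Step 8
Reactants: 15 ethyl (2E,4S,5S)-5-[(tert-butyldimethylsilyl)oxy]-4-[3-(4-methoxybenzyloxy)propyl]-3-methylnona-2,8-dienoate
Product: 16 ethyl (2E,4S,5S)-5-[(tert-butyldimethylsilyl)oxy]-4-[3-(4-methoxybenzyloxy)propyl]-3-methyl-8-oxonon-2-enoate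
Conditions: PdCl2 (10 mol%), CuCl (redox co-catalyst), O2 (1 atm), DMF/H2O 7:1, rt
Reagents that add atoms: water, O
Why: Tsuji–Wacker oxidation: the monosubstituted alkene is hydroxypalladated at its internal carbon and gives the methyl ketone, while the electron-poor trisubstituted enoate does not compete for palladium. No acid is needed, so the silyl ether and the γ-centre C6 are not at risk.

Step 9
Reactants: 16 ethyl (2E,4S,5S)-5-[(tert-butyldimethylsilyl)oxy]-4-[3-(4-methoxybenzyloxy)propyl]-3-methyl-8-oxonon-2-enoate
Product: 18 ethyl 2-{(1S,2S,5S,6S)-5-[(tert-butyldimethylsilyl)oxy]-2-hydroxy-6-[3-(4-methoxybenzyloxy)propyl]-1,2-dimethylcyclohexyl}acetate, via samarium ketyl 17 (not isolated)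
Conditions: SmI2 (0.1 M in THF, 2.5 equiv, added slowly), HMPA (8 equiv), t-BuOH (2 equiv), THF, −78 → −20 °C; cold aq. NaHCO3
Reagents that add atoms: none
Why: The closest known reaction type is the SmI2-mediated ketyl–olefin reductive cyclisation of a ketone onto a tethered α,β-unsaturated ester, here building a quaternary carbon. Divalent samarium, made more reducing by HMPA, transfers one electron to the C10 carbonyl to give ketyl 17, whose carbon adds to the β-carbon C11 of the enoate; the ester-stabilised radical at C12 takes a second electron and the samarium enolate is protonated by t-BuOH. The ring C6–C11 closes in the 6-exo-trig mode, with C12 left outside the ring. C11 is controlled by C6: the chair transition state keeps the C6 arm and the C7 silyloxy group equatorial (their trans relation comes from the syn-aldol), and allylic 1,3-strain between the C12–H bond and C7 holds the enoate terminus pseudo-equatorial, so the C12–C13 arm ends up trans to the C6 arm and the C11 methyl axial. C10 is controlled by the bulky HMPA-solvated O–Sm group, which takes the pseudo-equatorial site away from the ester-bearing carbon; this puts the C10 methyl axial, anti to the C11 methyl, and the hydroxyl trans to the acetate arm. The step needs cyclisation to outrun simple reduction of ketone or enoate; slow addition of the reductant and the conformational bias of the (E)-enoate serve this, and the benzyl-type ether, the silyl ether and the ester are inert to the reagent. A cold buffered work-up is used to limit closure of the γ-hydroxy ester to a lactone.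

Step 10
Reactants: 18 ethyl 2-{(1S,2S,5S,6S)-5-[(tert-butyldimethylsilyl)oxy]-2-hydroxy-6-[3-(4-methoxybenzyloxy)propyl]-1,2-dimethylcyclohexyl}acetate
Product: 19 triethylsilyl ether of 18 at the tertiary C10 oxygen (ring configuration as in 18)
Conditions: Et3SiOTf, 2,6-lutidine, CH2Cl2, −78 → 0 °C
Reagents that add atoms: triethylsilyl triflate, CC[Si](CC)(CC)OS(=O)(=O)C(F)(F)F
Why: Silyl triflates silylate hindered tertiary alcohols; the C10 oxygen must be capped because a free 1,4-hydroxy iodide would close to a cyclic ether and would protonate the organozinc of step 15.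

Step 11
Reactants: 19 triethylsilyl ether of 18 at the tertiary C10 oxygen
Product: 20 primary alcohol: the CH2CO2Et arm of 19 reduced to CH2CH2OH (C12–C13), all else unchanged
Conditions: LiAlH4, Et2O, 0 °C; aq. KNaC4H4O6
Reagents that add atoms: none
Why: Hydride reduction of the ester to the primary alcohol; silyl and benzyl ethers are inert, and a silyl shift from O10 to O13 would need a seven-membered silicate and is not expected.

Step 12
Reactants: 20 primary alcohol with C13–OH
Product: 21 primary iodide with C13–I, otherwise as 20
Conditions: I2, PPh3, imidazole, CH2Cl2, 0 °C → rt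
Reagents that add atoms: iodine, II
Why: Appel-type iodination of a primary alcohol through the alkoxyphosphonium salt; imidazole buffers the acid so the tertiary silyl ether stays on, and the capped C10 oxygen cannot cyclise onto C13.

Step 13
Reactants: 22 (E)-geranylacetone, (5E)-6,10-dimethylundeca-5,9-dien-2-one
Product: 24 (5E)-6,10-dimethylundeca-5,9-dien-1-yne, via enol diethyl phosphate 23 (not isolated)
Conditions: LiN(i-Pr)2, THF, −78 °C; ClP(O)(OEt)2, −78 °C → rt; then LiN(i-Pr)2 (2.3 equiv), −78 °C → rt; H2O
Reagents that add atoms: none
Why: Negishi's methyl ketone-to-alkyne sequence: kinetic deprotonation on the methyl side, O-phosphorylation and base-induced elimination give the terminal alkyne without touching the trisubstituted alkenes.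

Step 14
Reactants: 24 (5E)-6,10-dimethylundeca-5,9-dien-1-yne
Product: 26 (1E,5E)-1-iodo-2,6,10-trimethylundeca-1,5,9-triene, via alkenyldimethylalane 25 (not isolated)
Conditions: Me3Al, Cp2ZrCl2 (25 mol%), CH2Cl2, rt; then I2, THF, −30 → 0 °C
Reagents that add atoms: trimethylaluminium, C[Al](C)C; iodine, II
Why: Zirconium-catalysed methylalumination (Negishi carboalumination) adds methyl and aluminium syn across the alkyne with aluminium at the terminus; iodinolysis of the carbon–aluminium bond with retention gives the (E)-alkenyl iodide.

Step 15
Reactants: 21 primary iodide with C13–I; 26 (1E,5E)-1-iodo-2,6,10-trimethylundeca-1,5,9-triene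
Product: 28 coupled product: ring of 18 carrying the complete (E,E)-homofarnesyl chain C12–C23 at C11 with 3-O-PMB 7-O-TBS 10-O-TES protection, via alkylzinc iodide 27 (not isolated)
Conditions: Zn dust (activated with BrCH2CH2Br and Me3SiCl), LiCl, THF, 40 °C; then 26, Pd(PPh3)4 (5 mol%), THF, 50 °C
Reagents that add atoms: none
Why: Negishi sp3–sp2 cross-coupling: zinc inserts into the primary C–I bond, the alkylzinc transmetalates to the alkenylpalladium iodide formed from 26 and zerovalent palladium, and reductive elimination forms C13–C14. Reductive elimination is faster than β-hydride elimination for a primary alkyl group, the alkene geometry of 26 is retained, and the ethers are inert to the organozinc.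

Step 16
Reactants: 28 coupled product with 3-O-PMB 7-O-TBS 10-O-TES protection
Product: 29 diol with free C7 secondary and C10 tertiary hydroxyls, 3-O-PMB retained
Conditions: n-Bu4NF, THF, rt → 50 °C
Reagents that add atoms: none
Why: Fluoride cleaves both silyl ethers, driven by the strength of the Si–F bond; the benzyl-type ether and the alkenes are untouched.

Step 17
Reactants: 29 diol with free C7 and C10 hydroxyls
Product: 30 C7 ketone with free C10 tertiary hydroxyl, 3-O-PMB retained
Conditions: Dess–Martin periodinane, NaHCO3, CH2Cl2, 0 °C → rt
Reagents that add atoms: none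
Why: Dess–Martin oxidation of the secondary alcohol under buffered conditions; the tertiary alcohol cannot be oxidised, and the α-centre C6 already sits in its more stable equatorial arrangement, so epimerisation is not a concern.

Step 18
Reactants: 30 C7 ketone
Product: 31 tertiary allylic alcohol: 2-propenyl group and hydroxyl on C7 (hydroxyl expected axial, cis to the C11 methyl), C10 hydroxyl free, 3-O-PMB retained
Conditions: CeCl3 (anhydrous), CH2=C(CH3)MgBr, THF, −78 °C; then 30, −78 → 0 °C; aq. NH4Cl
Reagents that add atoms: isopropenylmagnesium bromide, C=C(C)[Mg]Br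
Why: Organocerium (Imamoto) 1,2-addition: the weakly basic, oxophilic reagent adds to hindered enolisable ketones, with one equivalent spent on the C10 hydroxyl. Attack is expected along the equatorial direction, away from the axial C11 methyl; the new carbinol centre is erased in step 19, so its configuration is not critical.

Step 19
Reactants: 31 tertiary allylic alcohol at C7
Product: 34 3-O-(4-methoxybenzyl)iridal, via tertiary chromate ester 32 (not isolated), via primary allylic chromate ester 33 (not isolated)
Conditions: pyridinium chlorochromate (C5H5NH)[CrO3Cl] (3 equiv), SiO2, CH2Cl2, rt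
Reagents that add atoms: pyridinium chlorochromate, [O-][Cr](=O)(=O)Cl.c1cc[nH+]cc1
Why: Babler–Dauben oxidative transposition: the tertiary allylic alcohol gives chromate 32, a [3,3]-sigmatropic shift moves oxygen to C1 and the double bond to C7=C2 (33), and the primary chromate is oxidised to the aldehyde by hexavalent chromium. In the shift the 2-propenyl group should turn its methyl towards the ring methylene C8 and its small CH2 terminus towards the branched C6, which places C1 cis to C6, the (Z) geometry of the target. The C10 alcohol is tertiary and non-allylic and cannot react further.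

Step 20
Reactants: 34 3-O-(4-methoxybenzyl)iridal
Product: 35 iridal
Conditions: DDQ, CH2Cl2/pH 7 phosphate buffer 10:1, 0 °C
Reagents that add atoms: none
Why: Oxidative cleavage of the 4-methoxybenzyl ether by DDQ through the benzylic oxocarbenium ion, which water hydrolyses; the neutral buffered medium spares the enal, the tertiary alcohol and the trisubstituted alkenes.

## Compound list

1 | δ-valerolactone | O=C1CCCCO1 | starting material
2 | potassium 5-hydroxypentanoate | [K+].[O-]C(=O)CCCCO | intermediate
3 | 5-[(4-methoxybenzyl)oxy]pentanoic acid | OC(=O)CCCCOCc1ccc(OC)cc1 | intermediate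
4 | (R)-4-benzyl-1,3-oxazolidin-2-one | O=C1N[C@H](Cc2ccccc2)CO1 | starting material
5 | 5-[(4-methoxybenzyl)oxy]pentanoic pivalic anhydride | CC(C)(C)C(=O)OC(=O)CCCCOCc1ccc(OC)cc1 | intermediate
6 | (R)-4-benzyl-3-{5-[(4-methoxybenzyl)oxy]pentanoyl}-1,3-oxazolidin-2-one | O=C1OC[C@@H](Cc2ccccc2)N1C(=O)CCCCOCc1ccc(OC)cc1 | intermediate
7 | pent-4-enal | C=CCCC=O | starting material
8 | dibutylboron (Z)-enolate of 6 | CCCCB(CCCC)O/C(=C\CCCOCc1ccc(OC)cc1)N1C(=O)OC[C@H]1Cc1ccccc1 | intermediate
9 | (R)-4-benzyl-3-{(2R,3S)-3-hydroxy-2-[3-(4-methoxybenzyloxy)propyl]hept-6-enoyl}-1,3-oxazolidin-2-one | O=C1OC[C@@H](Cc2ccccc2)N1C(=O)[C@H](CCCOCc1ccc(OC)cc1)[C@@H](O)CCC=C | intermediate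
10 | (2R,3S)-3-hydroxy-N-methoxy-2-[3-(4-methoxybenzyloxy)propyl]-N-methylhept-6-enamide | CON(C)C(=O)[C@H](CCCOCc1ccc(OC)cc1)[C@@H](O)CCC=C | intermediate
11 | (2R,3S)-3-[(tert-butyldimethylsilyl)oxy]-N-methoxy-2-[3-(4-methoxybenzyloxy)propyl]-N-methylhept-6-enamide | CON(C)C(=O)[C@H](CCCOCc1ccc(OC)cc1)[C@@H](O[Si](C)(C)C(C)(C)C)CCC=C | intermediate
12 | (3R,4S)-4-[(tert-butyldimethylsilyl)oxy]-3-[3-(4-methoxybenzyloxy)propyl]oct-7-en-2-one | CC(=O)[C@H](CCCOCc1ccc(OC)cc1)[C@@H](O[Si](C)(C)C(C)(C)C)CCC=C | intermediate
13 | triethyl phosphonoacetate | CCOC(=O)CP(=O)(OCC)OCC | starting material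
14 | sodium salt of triethyl phosphonoacetate | CCOC(=O)[CH-]P(=O)(OCC)OCC.[Na+] | intermediate
15 | ethyl (2E,4S,5S)-5-[(tert-butyldimethylsilyl)oxy]-4-[3-(4-methoxybenzyloxy)propyl]-3-methylnona-2,8-dienoate | CCOC(=O)/C=C(\C)[C@H](CCCOCc1ccc(OC)cc1)[C@@H](O[Si](C)(C)C(C)(C)C)CCC=C | intermediate
16 | ethyl (2E,4S,5S)-5-[(tert-butyldimethylsilyl)oxy]-4-[3-(4-methoxybenzyloxy)propyl]-3-methyl-8-oxonon-2-enoate | CC(=O)CC[C@H](O[Si](C)(C)C(C)(C)C)[C@@H](CCCOCc1ccc(OC)cc1)/C(C)=C/C(=O)OCC | intermediate
17 | samarium ketyl of 16 (C10 radical, O–SmI2; HMPA ligands omitted) | C[C](O[Sm](I)I)CC[C@H](O[Si](C)(C)C(C)(C)C)[C@@H](CCCOCc1ccc(OC)cc1)/C(C)=C/C(=O)OCC | intermediate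
18 | ethyl 2-{(1S,2S,5S,6S)-5-[(tert-butyldimethylsilyl)oxy]-2-hydroxy-6-[3-(4-methoxybenzyloxy)propyl]-1,2-dimethylcyclohexyl}acetate | CCOC(=O)C[C@@]1(C)[C@H](CCCOCc2ccc(OC)cc2)[C@@H](O[Si](C)(C)C(C)(C)C)CC[C@]1(C)O | intermediate
19 | 10-O-triethylsilyl ether of 18 | CCOC(=O)C[C@@]1(C)[C@H](CCCOCc2ccc(OC)cc2)[C@@H](O[Si](C)(C)C(C)(C)C)CC[C@]1(C)O[Si](CC)(CC)CC | intermediate
20 | primary alcohol (C13–OH) from 19 | OCC[C@@]1(C)[C@H](CCCOCc2ccc(OC)cc2)[C@@H](O[Si](C)(C)C(C)(C)C)CC[C@]1(C)O[Si](CC)(CC)CC | intermediate
21 | primary iodide (C13–I) | ICC[C@@]1(C)[C@H](CCCOCc2ccc(OC)cc2)[C@@H](O[Si](C)(C)C(C)(C)C)CC[C@]1(C)O[Si](CC)(CC)CC | intermediate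
22 | (E)-geranylacetone | CC(C)=CCC/C(C)=C/CCC(C)=O | starting material
23 | diethyl (5E)-6,10-dimethylundeca-1,5,9-trien-2-yl phosphate | CC(C)=CCC/C(C)=C/CCC(=C)OP(=O)(OCC)OCC | intermediate
24 | (5E)-6,10-dimethylundeca-5,9-dien-1-yne | CC(C)=CCC/C(C)=C/CCC#C | intermediate
25 | dimethyl[(1E,5E)-2,6,10-trimethylundeca-1,5,9-trienyl]alane | CC(C)=CCC/C(C)=C/CC/C(C)=C/[Al](C)C | intermediate
26 | (1E,5E)-1-iodo-2,6,10-trimethylundeca-1,5,9-triene | CC(C)=CCC/C(C)=C/CC/C(C)=C/I | intermediate
27 | alkylzinc iodide from 21 | I[Zn]CC[C@@]1(C)[C@H](CCCOCc2ccc(OC)cc2)[C@@H](O[Si](C)(C)C(C)(C)C)CC[C@]1(C)O[Si](CC)(CC)CC | intermediate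
28 | coupled product, 3-O-PMB 7-O-TBS 10-O-TES | CC(C)=CCC/C(C)=C/CC/C(C)=C/CC[C@@]1(C)[C@H](CCCOCc2ccc(OC)cc2)[C@@H](O[Si](C)(C)C(C)(C)C)CC[C@]1(C)O[Si](CC)(CC)CC | intermediate
29 | C7,C10-diol, 3-O-PMB | CC(C)=CCC/C(C)=C/CC/C(C)=C/CC[C@@]1(C)[C@H](CCCOCc2ccc(OC)cc2)[C@@H](O)CC[C@]1(C)O | intermediate
30 | C7 ketone, 3-O-PMB | CC(C)=CCC/C(C)=C/CC/C(C)=C/CC[C@@]1(C)[C@H](CCCOCc2ccc(OC)cc2)C(=O)CC[C@]1(C)O | intermediate
31 | C7 2-propenyl carbinol, 3-O-PMB | CC(C)=CCC/C(C)=C/CC/C(C)=C/CC[C@@]1(C)[C@H](CCCOCc2ccc(OC)cc2)[C@@](O)(C(C)=C)CC[C@]1(C)O | intermediate
32 | pyridinium salt of the C7 tertiary chromate ester | CC(C)=CCC/C(C)=C/CC/C(C)=C/CC[C@@]1(C)[C@H](CCCOCc2ccc(OC)cc2)[C@@](O[Cr](=O)(=O)[O-])(C(C)=C)CC[C@]1(C)O.c1cc[nH+]cc1 | intermediate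
33 | pyridinium salt of the C1 primary allylic chromate ester | CC(C)=CCC/C(C)=C/CC/C(C)=C/CC[C@@]1(C)[C@H](CCCOCc2ccc(OC)cc2)/C(=C(/C)CO[Cr](=O)(=O)[O-])CC[C@]1(C)O.c1cc[nH+]cc1 | intermediate
34 | 3-O-(4-methoxybenzyl)iridal | CC(C)=CCC/C(C)=C/CC/C(C)=C/CC[C@@]1(C)[C@H](CCCOCc2ccc(OC)cc2)/C(=C(/C)C=O)CC[C@]1(C)O | intermediate
35 | iridal, (6R,10S,11S) | CC(C)=CCC/C(C)=C/CC/C(C)=C/CC[C@@]1(C)[C@H](CCCO)/C(=C(/C)C=O)CC[C@]1(C)O | target

## Step count and least certain steps

Total step count: 20. Longest linear sequence: 18 steps (steps 1–12 and 15–20); steps 13 and 14 make the chain fragment.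

Step 9 (key step). The most likely failure is reduction without ring closure: the ketyl or the enoate radical anion takes a second electron and a proton before the C10–C11 bond forms, because addition to a β,β-disubstituted acceptor that builds a quaternary carbon is slow. A second risk is erosion of facial control at C10 if the samarium alkoxide chelates the ester instead of staying away from it. The fallback sets out from 16 and returns at 18: a cathodic electroreductive cyclisation (Hg pool cathode, Et4NOTs, CH3CN, dimethyl malonate as proton donor). There no coordinating lanthanide is involved, the enoate radical anion is the likely initiating species and the electron supply is set by the potential. No new compound arises on this path (F0).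

Step 19 (with step 18). Control of alkene geometry may be poor if the tertiary chromate ionises to an allyl cation instead of rearranging in concert, and dehydration to a diene may compete. The enal, once formed, may also isomerise through its dienol. The fallback sets out from ketone 30 and returns at 34. A Horner–Wadsworth–Emmons reaction with diethyl (1-cyanoethyl)phosphonate (NaH, THF, reflux; one extra equivalent of base for the C10 hydroxyl) should give the tetrasubstituted unsaturated nitrile F1, in which the rod-like nitrile is expected on the hindered C6 side and geometric isomers can be separated. Reduction with i-Bu2AlH (toluene, −78 °C) and mild hydrolysis of the aldimine then gives 34.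

Step 7. Enolisation towards C6 during a slow olefination of an α-branched ketone at reflux could epimerise C6 or expel the silanolate, and (E)-selectivity may be incomplete. The fallback sets out from Weinreb amide 11 and returns at 15. Reduction with i-Bu2AlH (THF, −78 °C) gives the aldehyde F2, Ohira–Bestmann homologation (dimethyl 1-diazo-2-oxopropylphosphonate, K2CO3, MeOH) gives the terminal alkyne F3, and zirconium-catalysed methylalumination (Me3Al, Cp2ZrCl2) followed by ClCO2Et gives 15 with the geometry fixed by syn-carbometalation.

Step 15. Zinc insertion may be sluggish, the organozinc may be protonated by adventitious moisture, and β-hydride elimination or homocoupling may occur at palladium. The fallback sets out from iodide 21 and returns at 28. Iodine–lithium exchange (t-BuLi, Et2O, −78 °C) and capture with B-methoxy-9-borabicyclo[3.3.1]nonane gives the lithium borinate F4, which is coupled with 26 under B-alkyl Suzuki–Miyaura conditions (PdCl2(dppf), aq. K3PO4, DMF, rt).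

Step 10. Silylation of the hindered tertiary hydroxyl may be incomplete, or 18 may already have closed to the trans-fused γ-lactone F5, which has no hydroxyl left to protect. The fallback sets out from 18 (or from F5) and returns at 20. LiAlH4 reduces either compound to the 1,4-diol F6, excess Et3SiOTf with 2,6-lutidine gives the bis(triethylsilyl) ether F7, and brief treatment with pyridinium p-toluenesulfonate in MeOH at 0 °C removes only the primary silyl group to give 20.

## Further compounds

F0 | step 9 | none | none
F1 | step 19 | tetrasubstituted unsaturated nitrile (C1 as C≡N, cis to C6), 3-O-PMB | CC(C)=CCC/C(C)=C/CC/C(C)=C/CC[C@@]1(C)[C@H](CCCOCc2ccc(OC)cc2)/C(=C(/C)C#N)CC[C@]1(C)O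
F2 | step 7 | (2R,3S)-3-[(tert-butyldimethylsilyl)oxy]-2-[3-(4-methoxybenzyloxy)propyl]hept-6-enal | O=C[C@H](CCCOCc1ccc(OC)cc1)[C@@H](O[Si](C)(C)C(C)(C)C)CCC=C
F3 | step 7 | (3S,4S)-4-[(tert-butyldimethylsilyl)oxy]-3-[3-(4-methoxybenzyloxy)propyl]oct-7-en-1-yne | C#C[C@H](CCCOCc1ccc(OC)cc1)[C@@H](O[Si](C)(C)C(C)(C)C)CCC=C
F4 | step 15 | lithium B-alkyl-B-methoxy-9-borabicyclo[3.3.1]nonane borinate from 21 | [Li+].CO[B-]1(CC[C@@]2(C)[C@H](CCCOCc3ccc(OC)cc3)[C@@H](O[Si](C)(C)C(C)(C)C)CC[C@]2(C)O[Si](CC)(CC)CC)C2CCCC1CCC2
F5 | step 10 | trans-fused γ-lactone of 18 (O10–C13) | O=C1C[C@@]2(C)[C@H](CCCOCc3ccc(OC)cc3)[C@@H](O[Si](C)(C)C(C)(C)C)CC[C@]2(C)O1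
F6 | step 10 | 1,4-diol (C13–OH and C10–OH) | OCC[C@@]1(C)[C@H](CCCOCc2ccc(OC)cc2)[C@@H](O[Si](C)(C)C(C)(C)C)CC[C@]1(C)O
F7 | step 10 | bis(triethylsilyl) ether of F6 | CC[Si](CC)(CC)OCC[C@@]1(C)[C@H](CCCOCc2ccc(OC)cc2)[C@@H](O[Si](C)(C)C(C)(C)C)CC[C@]1(C)O[Si](CC)(CC)CC
A1 | alternative 1 | 2-allyl-3-homofarnesyl-3,4-dimethyl-4-(triethylsilyloxy)cyclohexanone | CC(C)=CCC/C(C)=C/CC/C(C)=C/CC[C@@]1(C)[C@H](CC=C)C(=O)CC[C@]1(C)O[Si](CC)(CC)CC
A2 | alternative 1 | (4S)-3,4-dimethyl-4-(triethylsilyloxy)cyclohex-2-en-1-one | CC1=CC(=O)CC[C@]1(C)O[Si](CC)(CC)CC
A3 | alternative 1 | homofarnesyl iodide, (3E,7E)-1-iodo-4,8,12-trimethyltrideca-3,7,11-triene | CC(C)=CCC/C(C)=C/CC/C(C)=C/CCI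
A4 | alternative 2 | 2-allyl-3-homofarnesyl-4-hydroxy-3-methylcyclohexanone | CC(C)=CCC/C(C)=C/CC/C(C)=C/CC[C@@]1(C)[C@H](CC=C)C(=O)CC[C@@H]1O
A5 | alternative 2 | trans-10,11-epoxide tethered to the (Z)-trimethylsilyl enol ether at C7=C6 | CC(C)=CCC/C(C)=C/CC/C(C)=C/CC[C@]1(C)O[C@H]1CC/C(O[Si](C)(C)C)=C/CC=C
A6 | alternative 3 | cyclised tetrasubstituted enoate with C3 aldehyde and C10 triethylsilyl ether | CC(C)=CCC/C(C)=C/CC/C(C)=C/CC[C@@]1(C)[C@H](CCC=O)/C(=C(/C)C(=O)OCC)CC[C@@H]1O[Si](CC)(CC)CC
A7 | alternative 3 | acyclic (Z)-enol triflate with (E)-homoallylic alcohol | CC(C)=CCC/C(C)=C/CC/C(C)=C/CC[C@@](C)(/C=C/CCO)[C@H](CC/C(OS(=O)(=O)C(F)(F)F)=C(\C)C(=O)OCC)O[Si](CC)(CC)CC
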